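## Retrosynthetic overview

1. The target comes from its cyclic 11,12-bis(methyl acetal) 1β,6α-diacetate by acid hydrolysis; the 6α-OAc/5α-H pair comes from α-face hydroboration of a Δ5,7-diene, then acetylation.
2. The Δ5,7-diene with 9α-OH comes from vinylogous enolate hydroxylation at C9 of a drima-5,8-dien-11-al.
3. Key late coupling: intermolecular Diels–Alder of a C13 ring-A vinylcyclohexenyl acetate with a C6 ynal mono-acetal, forming C7–C8 and C9–C10 (ring B and the C10 quaternary centre).
4. The diene comes from CBS reduction and acetylation of a 3-vinyl dienone, made by Stork–Danheiser vinylation of a vinylogous ester of 2,4,4-trimethylcyclohexane-1,3-dione (Michael–Claisen annulation).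
5. The ynal comes from acrolein (bromination, acetalisation, double elimination, hydroxymethylation, oxidation). Ring order: ring A first, ring B in the coupling.

Assumptions: drimane numbering, β = face of the C10 methyl; the SMILES is read as (1R,5S,6S,9S,10R)-1β,6α-diacetoxy-9α-hydroxydrim-7-ene-11,12-dial. A one-pot sequence with no intermediate isolation is counted as one step.

## Fragment A: ring-A diene

**Step 1**
Reactants: 1, 2-methylpentan-3-one; 2, methyl acrylate
Product: 3, 2,4,4-trimethylcyclohexane-1,3-dione
Conditions: t-BuOK, THF, 0 °C to rt; aq. HCl work-up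
Reagents that add atoms: none
Why: Consecutive Michael–Claisen [3+3] annulation; Michael addition through the more substituted enolate followed by Claisen closure from the ethyl CH2 is the only pathway ending in an enolisable (deprotonated) 1,3-dione, which drives the equilibrium. No stereocentre.

**Step 2**
Reactants: 3, 2,4,4-trimethylcyclohexane-1,3-dione
Product: 4, 3-isobutoxy-2,6,6-trimethylcyclohex-2-en-1-one
Conditions: i-BuOH, TsOH (cat.), PhMe, reflux, Dean–Stark
Reagents that add atoms: isobutanol, CC(C)CO
Why: Acid-catalysed vinylogous ester formation under thermodynamic control places the alkoxy group on the carbonyl remote from the gem-dimethyl group; the minor regioisomer is removed by chromatography.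

**Step 3**
Reactants: 4, 3-isobutoxy-2,6,6-trimethylcyclohex-2-en-1-one
Product: 5, 3-ethenyl-2,4,4-trimethylcyclohex-2-en-1-one
Conditions: CH2=CHMgBr, CeCl3, THF, −78 to 0 °C; then 1 M HCl, rt
Reagents that add atoms: vinylmagnesium bromide, C=C[Mg]Br
Why: Stork–Danheiser transposition; organocerium 1,2-addition to the hindered carbonyl, then acid hydrolysis/dehydration moves the carbonyl and leaves the vinyl group next to the quaternary carbon.

**Step 4**
Reactants: 5, 3-ethenyl-2,4,4-trimethylcyclohex-2-en-1-one
Product: 6, (1R)-3-ethenyl-2,4,4-trimethylcyclohex-2-en-1-ol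
Conditions: (S)-Me-CBS (20 mol %), catecholborane, PhMe, −78 °C
Reagents that add atoms: none
Why: Corey–Bakshi–Shibata reduction; the α-methyl-substituted alkenyl arm acts as the large group, so the (S)-catalyst gives the (R)-carbinol (future C1), and catecholborane at −78 °C does not hydroborate the diene.

**Step 5**
Reactants: 6, (1R)-3-ethenyl-2,4,4-trimethylcyclohex-2-en-1-ol
Product: 7, (1R)-3-ethenyl-2,4,4-trimethylcyclohex-2-en-1-yl acetate
Conditions: Ac2O, Et3N, DMAP (cat.), CH2Cl2, 0 °C to rt
Reagents that add atoms: acetic anhydride, CC(=O)OC(C)=O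
Why: DMAP-catalysed acylation installs the C1 acetate of the target with retention at the stereocentre.

## Fragment B: ynal dienophile

**Step 6**
Reactants: 8, acrolein
Product: 9, 2,3-dibromopropanal (racemic)
Conditions: Br2, CH2Cl2, 0 °C
Reagents that add atoms: bromine, BrBr
Why: Electrophilic anti-addition of bromine to the alkene; the stereocentre is removed again in step 8.

**Step 7**
Reactants: 9, 2,3-dibromopropanal
Product: 10, 2,3-dibromo-1,1-dimethoxypropane
Conditions: HC(OMe)3, MeOH, HCl (cat.), rt
Reagents that add atoms: trimethyl orthoformate, COC(OC)OC; methanol, CO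
Why: Acid-catalysed acetalisation (orthoformate as water scavenger) protects the aldehyde before strong base.

**Step 8**
Reactants: 10, 2,3-dibromo-1,1-dimethoxypropane
Product: 11, 3,3-dimethoxyprop-1-yne
Conditions: 50% aq. NaOH, n-Bu4NHSO4, pentane, rt
Reagents that add atoms: none
Why: Phase-transfer double E2 dehydrobromination gives the terminal alkyne; the acetal is base-stable.

**Step 9**
Reactants: 11, 3,3-dimethoxyprop-1-yne
Product: 12, 4,4-dimethoxybut-2-yn-1-ol
Conditions: n-BuLi, THF, −78 °C; (CH2O)n, −78 °C to rt
Reagents that add atoms: formaldehyde (paraformaldehyde), C=O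
Why: Lithium acetylide addition to formaldehyde (hydroxymethylation).

**Step 10**
Reactants: 12, 4,4-dimethoxybut-2-yn-1-ol
Product: 13, 4,4-dimethoxybut-2-ynal
Conditions: activated MnO2, CH2Cl2, rt
Reagents that add atoms: none
Why: MnO2 oxidises the propargylic alcohol to the ynal under neutral conditions that leave the acetal intact.

## Coupling and endgame

**Step 11**
Reactants: 7, (1R)-3-ethenyl-2,4,4-trimethylcyclohex-2-en-1-yl acetate; 13, 4,4-dimethoxybut-2-ynal (2 equiv)
Product: 14, 1β-acetoxy-12,12-dimethoxydrima-5,8-dien-11-al (10β-CH3)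
Conditions: BHT (cat.), PhMe (2 M), 100 °C, sealed tube, 36–48 h
Reagents that add atoms: none
Why: Thermal intermolecular Diels–Alder; "ortho" regiochemistry bonds the formyl-bearing alkyne carbon to the substituted terminus (C10) and the acetal-bearing carbon to the vinyl CH2 (C7), and the dienophile adds to the face opposite the C1 acetate, so the new C10 methyl is cis to the acetate (1β-OAc, 10β-CH3).

**Step 12**
Reactants: 14, 1β-acetoxy-12,12-dimethoxydrima-5,8-dien-11-al
Product: 15, 1β-acetoxy-9α-hydroxy-11,12-dimethoxy-11,12-epoxydrima-5,7-diene (cyclic bis-acetal, anomer mixture at C11/C12)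
Conditions: KHMDS (1.1 equiv), THF, −78 °C; 2-(phenylsulfonyl)-3-phenyloxaziridine, −78 °C; then CSA, MeOH, −78 °C to rt (one pot)
Reagents that add atoms: Davis oxaziridine, O=S(=O)(c1ccccc1)N1OC1c1ccccc1 (adds O); methanol, CO (exchanges into the acetal OMe groups)
Why: γ-Deprotonation at the doubly allylic C7 gives the extended enolate, which undergoes Davis α-hydroxylation at C9 from the α-face opposite the C10 methyl (leaving the 5,7-diene); the acidic methanol quench isomerises the hydroxy-aldehyde/dimethyl acetal pair to the cyclic bis-acetal, masking the aldehyde for step 13.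

**Step 13**
Reactants: 15, 1β-acetoxy-9α-hydroxy-11,12-dimethoxy-11,12-epoxydrima-5,7-diene
Product: 16, 1β-acetoxy-11,12-dimethoxy-11,12-epoxydrim-7-ene-6α,9α-diol (5α-H)
Conditions: BH3·THF (3 equiv), THF, 0 °C to rt; then NaBO3·4H2O, THF/H2O, rt
Reagents that add atoms: sodium perborate, [Na+].[Na+].O[B-]1(O)OO[B-](O)(O)OO1 (adds O)
Why: Brown hydroboration–oxidation of the 5,7-diene, as with steroidal 5,7-dienes; syn addition across C5=C6 from the α-face (β-face blocked by the C10 and C4β methyls) with boron on C6 sets 5α-H and 6α-OH, while the oxygen-deactivated C7=C8 is left.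

**Step 14**
Reactants: 16, 1β-acetoxy-11,12-dimethoxy-11,12-epoxydrim-7-ene-6α,9α-diol
Product: 17, 1β,6α-diacetoxy-11,12-dimethoxy-11,12-epoxydrim-7-en-9α-ol
Conditions: Ac2O, pyridine, DMAP (cat.), CH2Cl2, 0 °C to rt
Reagents that add atoms: acetic anhydride, CC(=O)OC(C)=O
Why: Acylation of the equatorial secondary 6α-OH; the tertiary 9-OH is too hindered, and any C1-OH freed in step 13 is re-acetylated.

**Step 15**
Reactants: 17, 1β,6α-diacetoxy-11,12-dimethoxy-11,12-epoxydrim-7-en-9α-ol
Product: 18, target
Conditions: 1 M aq. HCl, THF, 0 °C to rt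
Reagents that add atoms: water, O
Why: Acid-catalysed acetal hydrolysis releases both aldehydes (enal at C8, α-hydroxy aldehyde at C9); the acetates and the tertiary alcohol tolerate dilute acid at rt and no stereocentre is touched.

## Compound list

1 | 2-methylpentan-3-one | CCC(=O)C(C)C | starting material
2 | methyl acrylate | C=CC(=O)OC | starting material
3 | 2,4,4-trimethylcyclohexane-1,3-dione | CC1C(=O)CCC(C)(C)C1=O | intermediate
4 | 3-isobutoxy-2,6,6-trimethylcyclohex-2-en-1-one | CC1=C(OCC(C)C)CCC(C)(C)C1=O | intermediate
5 | 3-ethenyl-2,4,4-trimethylcyclohex-2-en-1-one | C=CC1=C(C)C(=O)CCC1(C)C | intermediate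
6 | (1R)-3-ethenyl-2,4,4-trimethylcyclohex-2-en-1-ol | C=CC1=C(C)[C@H](O)CCC1(C)C | intermediate
7 | (1R)-3-ethenyl-2,4,4-trimethylcyclohex-2-en-1-yl acetate | C=CC1=C(C)[C@H](OC(C)=O)CCC1(C)C | intermediate
8 | acrolein | C=CC=O | starting material
9 | 2,3-dibromopropanal (racemic) | O=CC(Br)CBr | intermediate
10 | 2,3-dibromo-1,1-dimethoxypropane (racemic) | COC(OC)C(Br)CBr | intermediate
11 | 3,3-dimethoxyprop-1-yne | C#CC(OC)OC | intermediate
12 | 4,4-dimethoxybut-2-yn-1-ol | OCC#CC(OC)OC | intermediate
13 | 4,4-dimethoxybut-2-ynal | O=CC#CC(OC)OC | intermediate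
14 | 1β-acetoxy-12,12-dimethoxydrima-5,8-dien-11-al | C12=CCC(C(OC)OC)=C(C=O)[C@@]1(C)[C@H](OC(C)=O)CCC2(C)C | intermediate
15 | 1β-acetoxy-9α-hydroxy-11,12-dimethoxy-11,12-epoxydrima-5,7-diene | C12=CC=C3C(OC)OC(OC)[C@]3(O)[C@@]1(C)[C@H](OC(C)=O)CCC2(C)C | intermediate
16 | 1β-acetoxy-11,12-dimethoxy-11,12-epoxydrim-7-ene-6α,9α-diol | O[C@H]1C=C3C(OC)OC(OC)[C@]3(O)[C@@]2(C)[C@H](OC(C)=O)CCC(C)(C)[C@H]12 | intermediate
17 | 1β,6α-diacetoxy-11,12-dimethoxy-11,12-epoxydrim-7-en-9α-ol | CC(=O)O[C@H]1C=C3C(OC)OC(OC)[C@]3(O)[C@@]2(C)[C@H](OC(C)=O)CCC(C)(C)[C@H]12 | intermediate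
18 | (1R,5S,6S,9S,10R)-1β,6α-diacetoxy-9α-hydroxydrim-7-ene-11,12-dial | CC(=O)O[C@H]1C=C(C=O)[C@](O)(C=O)[C@@]2(C)[C@H](OC(C)=O)CCC(C)(C)[C@H]12 | target

## Totals

Total step count: 15.
Longest linear sequence: 10 steps (steps 1–5 then 11–15; the dienophile arm, steps 6–10 then 11–15, is also 10).

## Three steps most likely to fail

1. **Step 11 (Diels–Alder).** The diene is hindered (Z-methyl on the reacting terminus) and the ynal may polymerise before it adds. Fallback: carry C1 as a TBS ether and use dimethyl acetylenedicarboxylate (from acetylenedicarboxylic acid, MeOH/H2SO4), the proven dienophile for this diene class. Then hydroxylate the diester dienolate at C9, reduce to the 9,11,12-triol, silylate the primary alcohols, acetylate C1/C6, desilylate and finish with a double Swern oxidation.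

2. **Step 12 (extended-enolate hydroxylation and acetal isomerisation).** Risks are γ- rather than α-oxidation and attack of the base on the C1 acetate. Fallback: epoxidise the tetrasubstituted enal of 14 (t-BuOOH, DBU, Weitz–Scheffer) to the 8α,9α-epoxy aldehyde, then open the epoxide by base-induced elimination through the allylic C7–H to give the same 9α-hydroxy-5,7-diene, and acetalise separately.

3. **Step 13 (diene hydroboration).** Risks are allylborane scrambling, attack at C7=C8, and loss of the acetate. Fallback: drop the hydroboration; hydrogenate C5=C6 at the stage of 14 (H2, Pd/C, α-face, giving 5α-H). After C9 hydroxylation, introduce the C6 oxygen by allylic oxidation of the Δ7 olefin to the 7-en-6-one (CrO3·3,5-dimethylpyrazole), Luche reduction to the 6β-alcohol, and Mitsunobu inversion with AcOH to the 6α-acetate.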